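**Assumptions (remarks on the chemistry)**
- Germacrane numbering is used throughout: ring carbons C1–C10, lactone C6–O–C12(=O)–C11, C13 the exocyclic methylene carbon, C14 the methyl on C10, C15 the methyl on C4.
- The sulfur-bearing carbon C10 is formed without stereocontrol in step 9 and carried as an epimeric mixture (left unspecified in the SMILES of 16, 17, 25–30); it becomes sp2 in step 18. The same holds for C1 of 29, C1/C10 of 30 and C11 of 32 and 33.
- The butenoyl group of 15 is an E/Z mixture; its geometry is lost in step 9.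

## Retrosynthetic overview
1. Target 35 ⇐ fluoride desilylation of 34 ⇐ Eschenmoser α-methylenation of lactone 31.
2. The ten-membered carbocycle (C1–C10) of 31 ⇐ Ramberg–Bäcklund ring contraction (SO2 extrusion) of the eleven-membered thiacycle S,S-dioxide 28, in which sulfur bridges C1 and C10. The enabling feature is the (Z)-C1=C10 trisubstituted alkene of the carbocycle: it lies between two sp3 carbons (C2, C9) and bears no stereocentre, so its two carbons can be held by a C–SO2–C bridge and the double bond regenerated on extrusion.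
3. 28 ⇐ sulfide 27 ⇐ intramolecular S-alkylation (C10 thiolate on C1–Cl) of acyclic lactone 25; 25 ⇐ Felkin reduction of the C8 ketone and Yamaguchi esterification with acid 23 (from tiglyl alcohol by Sharpless epoxidation and inverting epoxide hydrolysis).
4. trans-γ-Lactone (C6/C7) ⇐ Evans syn-aldol of succinate imide 10 with (E)-enal 7 (from (R)-epichlorohydrin by alkynylation and Zr-catalysed carboalumination).
5. Order of ring formation: γ-lactone (step 7), eleven-membered thiacycle (step 16), contraction to the ten-membered carbocycle (step 18).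

Key step: step 18

## Route

Step 1
Reactants: 1 (R)-epichlorohydrin
Product: 2 (2R)-1-chloropent-4-yn-2-ol
Conditions: HC≡CH, n-BuLi, THF, −78 °C; BF3·OEt2; 1, −78 °C; H2O
Reagents that add atoms: acetylene, C#C
Why: BF3-promoted SN2 opening of the epoxide by lithium acetylide at the unsubstituted carbon should leave the carbinol centre untouched (R retained) and the chloride in place at −78 °C.

Step 2
Reactants: 2 (2R)-1-chloropent-4-yn-2-ol
Product: 3 tert-butyl{[(2R)-1-chloropent-4-yn-2-yl]oxy}dimethylsilane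
Conditions: TBSCl, imidazole, DMF, rt
Reagents that add atoms: tert-butyldimethylsilyl chloride, CC(C)(C)[Si](C)(C)Cl
Why: Standard silylation of a secondary alcohol, which also prevents epoxide re-closure.

Step 3
Reactants: 3 tert-butyl{[(2R)-1-chloropent-4-yn-2-yl]oxy}dimethylsilane
Product: 6 (2E,5R)-5-[tert-butyl(dimethyl)silyl]oxy-6-chloro-3-methylhex-2-en-1-ol, via alkenylalane 4 (not isolated), via lithium alkenylaluminate 5 (not isolated)
Conditions: Me3Al, Cp2ZrCl2 (20 mol %), CH2Cl2, 0 °C → rt; n-BuLi, THF, −78 °C; (CH2O)n, → rt; aq. HCl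
Reagents that add atoms: trimethylaluminium, C[Al](C)C; paraformaldehyde (as formaldehyde), C=O
Why: Zr-catalysed carboalumination (Negishi) adds Me–Al syn across the terminal alkyne with Me on the internal carbon, and the derived aluminate is trapped by formaldehyde, so the E-trisubstituted C4=C5 alkene is fixed here.

Step 4
Reactants: 6 (2E,5R)-5-[tert-butyl(dimethyl)silyl]oxy-6-chloro-3-methylhex-2-en-1-ol
Product: 7 (2E,5R)-5-[tert-butyl(dimethyl)silyl]oxy-6-chloro-3-methylhex-2-enal
Conditions: MnO2, CH2Cl2, rt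
Reagents that add atoms: none
Why: Selective allylic oxidation with MnO2 should give the enal without E/Z isomerisation.

Step 5
Reactants: 8 (4S)-4-benzyl-1,3-oxazolidin-2-one; 9 methyl 4-chloro-4-oxobutanoate
Product: 10 methyl 4-[(4S)-4-benzyl-2-oxo-1,3-oxazolidin-3-yl]-4-oxobutanoate
Conditions: n-BuLi, THF, −78 °C; then 9
Reagents that add atoms: none
Why: N-Acylation of the lithiated oxazolidinone by the acid chloride is faster than attack at the methyl ester.

Step 6
Reactants: 10 methyl 4-[(4S)-4-benzyl-2-oxo-1,3-oxazolidin-3-yl]-4-oxobutanoate; 7 (2E,5R)-5-[tert-butyl(dimethyl)silyl]oxy-6-chloro-3-methylhex-2-enal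
Product: 12 methyl (3S,4R,5E,8R)-3-[(4S)-4-benzyl-2-oxo-1,3-oxazolidine-3-carbonyl]-8-[tert-butyl(dimethyl)silyl]oxy-9-chloro-4-hydroxy-6-methylnon-5-enoate, via Z-boron enolate 11 (not isolated)
Conditions: n-Bu2BOTf, Et3N, CH2Cl2, −78 → 0 °C; 7, −78 → 0 °C; pH 7 buffer, MeOH, H2O2
Reagents that add atoms: none
Why: Evans syn-aldol: the Z-boron enolate reacts through a closed chair transition state on the face away from the benzyl group, which sets C6 (R) and C7 together in the syn relation that becomes the trans-lactone.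

Step 7
Reactants: 12 aldol adduct
Product: 13 (2R,3S)-2-[(1E,4R)-4-[tert-butyl(dimethyl)silyl]oxy-5-chloro-2-methylpent-1-en-1-yl]-5-oxooxolane-3-carboxylic acid
Conditions: LiOH, H2O2, THF/H2O, 0 °C → rt; Na2SO3; 1 M HCl to pH 2
Reagents that add atoms: hydrogen peroxide, OO
Why: Hydroperoxide cleaves the exocyclic imide carbonyl selectively and the C6 hydroxyl closes onto the succinate ester carbon (γ-lactonisation with loss of methanol), giving the trans-4,5-disubstituted lactone acid without touching a stereocentre.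

Step 8
Reactants: 13 lactone acid
Product: 15 (4S,5R)-4-(but-2-enoyl)-5-[(1E,4R)-4-[tert-butyl(dimethyl)silyl]oxy-5-chloro-2-methylpent-1-en-1-yl]oxolan-2-one, via acid chloride 14 (not isolated)
Conditions: 1-chloro-N,N,2-trimethylprop-1-en-1-amine, CH2Cl2, 0 °C → rt; then 1-propenylmagnesium bromide, Fe(acac)3 (3 mol %), THF, −78 °C
Reagents that add atoms: 1-propenylmagnesium bromide, CC=C[Mg]Br
Why: Neutral acid chloride formation followed by Fe-catalysed acylation of the Grignard reagent at −78 °C should give the enone chemoselectively, since lactone and alkyl chloride react far more slowly than the acid chloride, and it avoids zerovalent palladium, which could ionise the allylic lactone.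

Step 9
Reactants: 15 enone
Product: 16 methyl 3-({4-[(2R,3S)-2-[(1E,4R)-4-[tert-butyl(dimethyl)silyl]oxy-5-chloro-2-methylpent-1-en-1-yl]-5-oxooxolan-3-yl]-4-oxobutan-2-yl}sulfanyl)propanoate (C10 epimers)
Conditions: methyl 3-sulfanylpropanoate, Et3N (10 mol %), CH2Cl2, 0 °C
Reagents that add atoms: methyl 3-sulfanylpropanoate, COC(=O)CCS
Why: Thia-Michael addition installs sulfur at C10 as a base-releasable thiol surrogate with no acyl group on sulfur that could migrate to the later C8 hydroxyl; the new C10 centre is not controlled and need not be.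

Step 10
Reactants: 16 β-sulfanyl ketone
Product: 17 methyl 3-({(4R)-4-hydroxy-4-[(2R,3R)-2-[(1E,4R)-4-[tert-butyl(dimethyl)silyl]oxy-5-chloro-2-methylpent-1-en-1-yl]-5-oxooxolan-3-yl]butan-2-yl}sulfanyl)propanoate (C10 epimers)
Conditions: LiBH(s-Bu)3, THF, −78 °C; AcOH at −78 °C
Reagents that add atoms: none
Why: Felkin–Anh-controlled ketone reduction: the bulky hydride attacks anti to the larger C6 branch on C7, which should give the 8R alcohol (C8–O anti to C11 in the C6–C9 zigzag), and the cold acidic quench prevents migration of the lactone acyl group to the new alkoxide.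

Step 11
Reactants: 18 (2E)-2-methylbut-2-en-1-ol
Product: 19 [(2R,3R)-2,3-dimethyloxiran-2-yl]methanol
Conditions: Ti(OiPr)4 (10 mol %), D-(−)-diethyl tartrate, t-BuOOH, MS 4 Å, CH2Cl2, −20 °C
Reagents that add atoms: tert-butyl hydroperoxide, CC(C)(C)OO
Why: Sharpless asymmetric epoxidation of an E-trisubstituted allylic alcohol; the D-tartrate ligand delivers oxygen to the face that gives the (2R,3R)-epoxide.

Step 12
Reactants: 19 epoxy alcohol
Product: 20 (2S,3R)-2,3-dimethyloxirane-2-carboxylic acid
Conditions: RuCl3·H2O (2 mol %), NaIO4, MeCN/CCl4/H2O, rt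
Reagents that add atoms: sodium periodate, [Na+].[O-]I(=O)(=O)=O
Why: RuO4-catalysed oxidation of the primary alcohol to the acid leaves the epoxide and both stereocentres intact (the descriptor at C2 changes only through priority).

Step 13
Reactants: 20 epoxy acid
Product: 21 (2S,3S)-2,3-dihydroxy-2-methylbutanoic acid
Conditions: H2O, HClO4 (cat.), 50 °C
Reagents that add atoms: water, O
Why: Acid-catalysed epoxide hydrolysis: water attacks C3 with inversion because the carboxyl group disfavours cationic character at the quaternary C2, which sets 3S and retains 2S.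

Step 14
Reactants: 21 dihydroxy acid
Product: 23 (2S,3S)-2-methyl-2,3-bis(triethylsilyloxy)butanoic acid, via tris-silylated ester 22 (not isolated)
Conditions: Et3SiOTf (3.5 equiv), 2,6-lutidine, CH2Cl2, 0 °C → rt; then MeOH/H2O, rt
Reagents that add atoms: triethylsilyl triflate, CC[Si](CC)(CC)OS(=O)(=O)C(F)(F)F
Why: Exhaustive silylation (the triflate also silylates the tertiary hydroxyl) followed by selective solvolysis of the labile silyl ester should give the acid in a form that is later unmasked by fluoride.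

Step 15
Reactants: 17 C8 alcohol; 23 (2S,3S)-2-methyl-2,3-bis(triethylsilyloxy)butanoic acid
Product: 25 the C8 ester of 17 with 23, methyl 3-({(4R)-4-{[(2S,3S)-2-methyl-2,3-bis(triethylsilyloxy)butanoyl]oxy}-4-[(2R,3R)-2-[(1E,4R)-4-[tert-butyl(dimethyl)silyl]oxy-5-chloro-2-methylpent-1-en-1-yl]-5-oxooxolan-3-yl]butan-2-yl}sulfanyl)propanoate (C10 epimers), via mixed anhydride 24 (not isolated)
Conditions: 2,4,6-trichlorobenzoyl chloride, Et3N, THF, rt; then 17, DMAP, toluene, 60 °C
Reagents that add atoms: none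
Why: Yamaguchi esterification through the mixed anhydride and the acylpyridinium ion is a standard answer to a hindered acid/secondary alcohol pair and does not touch C8 (retention).

Step 16
Reactants: 25 acyclic ester
Product: 27 macrocyclic sulfide (2R,4E,6R,7R,8R)-2-[tert-butyl(dimethyl)silyl]oxy-8-[(2S,3S)-2-methyl-2,3-bis(triethylsilyloxy)butanoyl]oxy-1,10-seco-13-norgermacr-4-en-12,6-olide with sulfur linking C1 and C10 (eleven-membered thiacycle, C10 epimers), via potassium thiolate 26 (not isolated)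
Conditions: KOtBu (2.2 equiv), KI (cat.), THF/DMF (0.002 M), −40 → 40 °C
Reagents that add atoms: none
Why: Base-induced retro-Michael loss of methyl acrylate unmasks the C10 thiolate, which closes the eleven-membered ring by intramolecular SN2 at the primary C1 chloride under high dilution, with the E-alkene and the trans-lactone limiting the conformational space.

Step 17
Reactants: 27 macrocyclic sulfide
Product: 28 the corresponding S,S-dioxide (eleven-membered cyclic sulfone, C10 epimers)
Conditions: (n-Pr4N)RuO4 (10 mol %), N-methylmorpholine N-oxide, MS 4 Å, MeCN, 40 °C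
Reagents that add atoms: N-methylmorpholine N-oxide, C[N+]1([O-])CCOCC1
Why: Perruthenate/N-oxide oxidation takes the sulfide to the sulfone under neutral anhydrous conditions that should spare both trisubstituted alkenes and the silyl ethers.

Step 18
Reactants: 28 eleven-membered cyclic sulfone
Product: 31 (1(10)Z,2R,4E,6R,7R,8R)-2-[tert-butyl(dimethyl)silyl]oxy-8-[(2S,3S)-2-methyl-2,3-bis(triethylsilyloxy)butanoyl]oxy-13-norgermacra-1(10),4-dien-12,6-olide, via 1-chloro sulfone 29 (not isolated), via episulfone 30 (not isolated)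
Conditions: LDA (2.2 equiv), THF, −78 °C; C2Cl6 (1.05 equiv), −78 °C; KOtBu (3 equiv), −78 → 0 °C; aq. NH4Cl
Reagents that add atoms: none
Why: Ramberg–Bäcklund reaction: LDA forms first the lactone enolate and then the less stabilised, more nucleophilic α-sulfonyl carbanion at the unhindered C1 methylene, which alone is chlorinated by one equivalent of C2Cl6; KOtBu then deprotonates C10, the carbanion displaces chloride at C1 in a 1,3-elimination to the episulfone 30, and cheletropic loss of SO2 leaves the C1=C10 alkene, so the eleven-membered thiacycle contracts to the ten-membered carbocycle. The closest known reaction type is the Ramberg–Bäcklund contraction of medium-ring α-halo sulfones to cycloalkenes, which has delivered trisubstituted Z-alkenes in lactone-fused medium carbocycles. The ten-membered ring is closed by the 3-exo-tet C1–C10 bond formation inside the thiacycle; no new stereocentre arises, and C2, C6, C7 and C8 carry no proton acidic enough to epimerise. The step needs Z over E geometry: the cis-fused episulfone (C2 and C9 syn) should be the kinetically favoured closure in a medium ring that already holds the E-C4=C5 alkene and the trans-lactone, SO2 extrusion is stereospecific, and the low temperature limits base-mediated epimerisation of the episulfone. It also needs site-selective chlorination, which the order of dianion reactivity and the stoichiometry of C2Cl6 should secure; the C10 epimers of 28 converge because C10 becomes sp2.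

Step 19
Reactants: 31 ring-contracted lactone
Product: 34 (1(10)Z,2R,4E,6R,7R,8R)-2-[tert-butyl(dimethyl)silyl]oxy-8-[(2S,3S)-2-methyl-2,3-bis(triethylsilyloxy)butanoyl]oxygermacra-1(10),4,11(13)-trien-12,6-olide, via Mannich base 32 (not isolated), via trimethylammonium iodide 33 (not isolated)
Conditions: LDA, THF, −78 °C; dimethyl(methylidene)ammonium iodide, −78 °C → rt; MeI, MeOH; DBU, CH2Cl2
Reagents that add atoms: dimethyl(methylidene)ammonium iodide, C=[N+](C)C.[I-]
Why: Eschenmoser methylenation: the lactone enolate (the only acidic C–H left; the C8 ester has no α-hydrogen) is aminomethylated at C11, and quaternisation followed by elimination gives the exocyclic methylene, so the C11 configuration of 32 is irrelevant.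

Step 20
Reactants: 34 silyl-protected target
Product: 35 CNP0402993.2, (1(10)Z,2R,4E,6R,7R,8R)-2-hydroxy-8-[(2S,3S)-2,3-dihydroxy-2-methylbutanoyl]oxygermacra-1(10),4,11(13)-trien-12,6-olide
Conditions: HF·pyridine, pyridine, THF, 0 °C → rt
Reagents that add atoms: none
Why: Buffered fluoride removes the three silyl ethers without the Brønsted acidity that could trigger transannular cyclisation of the 1(10),4-diene or ionisation of the allylic C2 alcohol.

## Compound list
1 | (R)-epichlorohydrin | ClC[C@H]1CO1 | starting material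
2 | (2R)-1-chloropent-4-yn-2-ol | C#CC[C@@H](O)CCl | intermediate
3 | tert-butyl{[(2R)-1-chloropent-4-yn-2-yl]oxy}dimethylsilane | C#CC[C@@H](O[Si](C)(C)C(C)(C)C)CCl | intermediate
4 | [(1E,4R)-4-[tert-butyl(dimethyl)silyl]oxy-5-chloro-2-methylpent-1-en-1-yl]dimethylalumane | C[Al](C)/C=C(\C)C[C@@H](O[Si](C)(C)C(C)(C)C)CCl | intermediate
5 | lithium butyl[(1E,4R)-4-[tert-butyl(dimethyl)silyl]oxy-5-chloro-2-methylpent-1-en-1-yl]dimethylaluminate | [Li+].CCCC[Al-](C)(C)/C=C(\C)C[C@@H](O[Si](C)(C)C(C)(C)C)CCl | intermediate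
6 | (2E,5R)-5-[tert-butyl(dimethyl)silyl]oxy-6-chloro-3-methylhex-2-en-1-ol | OC/C=C(\C)C[C@@H](O[Si](C)(C)C(C)(C)C)CCl | intermediate
7 | (2E,5R)-5-[tert-butyl(dimethyl)silyl]oxy-6-chloro-3-methylhex-2-enal | O=C/C=C(\C)C[C@@H](O[Si](C)(C)C(C)(C)C)CCl | intermediate
8 | (4S)-4-benzyl-1,3-oxazolidin-2-one | O=C1N[C@@H](Cc2ccccc2)CO1 | starting material
9 | methyl 4-chloro-4-oxobutanoate | COC(=O)CCC(Cl)=O | starting material
10 | methyl 4-[(4S)-4-benzyl-2-oxo-1,3-oxazolidin-3-yl]-4-oxobutanoate | COC(=O)CCC(=O)N1[C@@H](Cc2ccccc2)COC1=O | intermediate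
11 | Z-dibutylboron enolate of 10 | CCCCB(CCCC)O/C(=C\CC(=O)OC)N1[C@@H](Cc2ccccc2)COC1=O | intermediate
12 | methyl (3S,4R,5E,8R)-3-[(4S)-4-benzyl-2-oxo-1,3-oxazolidine-3-carbonyl]-8-[tert-butyl(dimethyl)silyl]oxy-9-chloro-4-hydroxy-6-methylnon-5-enoate | COC(=O)C[C@H](C(=O)N1[C@@H](Cc2ccccc2)COC1=O)[C@H](O)/C=C(\C)C[C@@H](O[Si](C)(C)C(C)(C)C)CCl | intermediate
13 | (2R,3S)-2-[(1E,4R)-4-[tert-butyl(dimethyl)silyl]oxy-5-chloro-2-methylpent-1-en-1-yl]-5-oxooxolane-3-carboxylic acid | O=C1C[C@H](C(O)=O)[C@@H](/C=C(\C)C[C@@H](O[Si](C)(C)C(C)(C)C)CCl)O1 | intermediate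
14 | acid chloride of 13 | O=C1C[C@H](C(Cl)=O)[C@@H](/C=C(\C)C[C@@H](O[Si](C)(C)C(C)(C)C)CCl)O1 | intermediate
15 | (4S,5R)-4-(but-2-enoyl)-5-[(1E,4R)-4-[tert-butyl(dimethyl)silyl]oxy-5-chloro-2-methylpent-1-en-1-yl]oxolan-2-one (E/Z mixture in the butenoyl group) | O=C1C[C@H](C(=O)C=CC)[C@@H](/C=C(\C)C[C@@H](O[Si](C)(C)C(C)(C)C)CCl)O1 | intermediate
16 | β-sulfanyl ketone, methyl 3-({4-[(2R,3S)-2-[(1E,4R)-4-[tert-butyl(dimethyl)silyl]oxy-5-chloro-2-methylpent-1-en-1-yl]-5-oxooxolan-3-yl]-4-oxobutan-2-yl}sulfanyl)propanoate (C10 epimers) | O=C1C[C@H](C(=O)CC(C)SCCC(=O)OC)[C@@H](/C=C(\C)C[C@@H](O[Si](C)(C)C(C)(C)C)CCl)O1 | intermediate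
17 | C8 alcohol, methyl 3-({(4R)-4-hydroxy-4-[(2R,3R)-2-[(1E,4R)-4-[tert-butyl(dimethyl)silyl]oxy-5-chloro-2-methylpent-1-en-1-yl]-5-oxooxolan-3-yl]butan-2-yl}sulfanyl)propanoate (C10 epimers) | O=C1C[C@H]([C@H](O)CC(C)SCCC(=O)OC)[C@@H](/C=C(\C)C[C@@H](O[Si](C)(C)C(C)(C)C)CCl)O1 | intermediate
18 | (2E)-2-methylbut-2-en-1-ol | C/C=C(\C)CO | starting material
19 | [(2R,3R)-2,3-dimethyloxiran-2-yl]methanol | C[C@H]1O[C@]1(C)CO | intermediate
20 | (2S,3R)-2,3-dimethyloxirane-2-carboxylic acid | C[C@H]1O[C@]1(C)C(O)=O | intermediate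
21 | (2S,3S)-2,3-dihydroxy-2-methylbutanoic acid | OC(=O)[C@@](C)(O)[C@H](C)O | intermediate
22 | triethylsilyl (2S,3S)-2-methyl-2,3-bis(triethylsilyloxy)butanoate | CC[Si](CC)(CC)OC(=O)[C@@](C)(O[Si](CC)(CC)CC)[C@H](C)O[Si](CC)(CC)CC | intermediate
23 | (2S,3S)-2-methyl-2,3-bis(triethylsilyloxy)butanoic acid | OC(=O)[C@@](C)(O[Si](CC)(CC)CC)[C@H](C)O[Si](CC)(CC)CC | intermediate
24 | mixed anhydride of 23 with 2,4,6-trichlorobenzoic acid | O=C(OC(=O)[C@@](C)(O[Si](CC)(CC)CC)[C@H](C)O[Si](CC)(CC)CC)c1c(Cl)cc(Cl)cc1Cl | intermediate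
25 | C8 ester of 17 with 23 (C10 epimers) | O=C1C[C@H]([C@H](OC(=O)[C@@](C)(O[Si](CC)(CC)CC)[C@H](C)O[Si](CC)(CC)CC)CC(C)SCCC(=O)OC)[C@@H](/C=C(\C)C[C@@H](O[Si](C)(C)C(C)(C)C)CCl)O1 | intermediate
26 | potassium C10 thiolate from 25 | O=C1C[C@H]([C@H](OC(=O)[C@@](C)(O[Si](CC)(CC)CC)[C@H](C)O[Si](CC)(CC)CC)CC(C)[S-])[C@@H](/C=C(\C)C[C@@H](O[Si](C)(C)C(C)(C)C)CCl)O1.[K+] | intermediate
27 | macrocyclic sulfide (eleven-membered thiacycle, S between C1 and C10; 2R,4E,6R,7R,8R; C10 epimers) | C1C(=O)O[C@@H]2/C=C(\C)C[C@@H](O[Si](C)(C)C(C)(C)C)CSC(C)C[C@@H](OC(=O)[C@@](C)(O[Si](CC)(CC)CC)[C@H](C)O[Si](CC)(CC)CC)[C@@H]12 | intermediate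
28 | S,S-dioxide of 27 (C10 epimers) | C1C(=O)O[C@@H]2/C=C(\C)C[C@@H](O[Si](C)(C)C(C)(C)C)CS(=O)(=O)C(C)C[C@@H](OC(=O)[C@@](C)(O[Si](CC)(CC)CC)[C@H](C)O[Si](CC)(CC)CC)[C@@H]12 | intermediate
29 | 1-chloro derivative of sulfone 28 (C1 and C10 epimers) | C1C(=O)O[C@@H]2/C=C(\C)C[C@@H](O[Si](C)(C)C(C)(C)C)C(Cl)S(=O)(=O)C(C)C[C@@H](OC(=O)[C@@](C)(O[Si](CC)(CC)CC)[C@H](C)O[Si](CC)(CC)CC)[C@@H]12 | intermediate
30 | cis-fused C1–C10 episulfone (thiirane 1,1-dioxide on the ten-membered ring, C2 and C9 syn) | C1C(=O)O[C@@H]2/C=C(\C)C[C@@H](O[Si](C)(C)C(C)(C)C)C3C(C)(S3(=O)=O)C[C@@H](OC(=O)[C@@](C)(O[Si](CC)(CC)CC)[C@H](C)O[Si](CC)(CC)CC)[C@@H]12 | intermediate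
31 | (1(10)Z,2R,4E,6R,7R,8R)-2-[tert-butyl(dimethyl)silyl]oxy-8-[(2S,3S)-2-methyl-2,3-bis(triethylsilyloxy)butanoyl]oxy-13-norgermacra-1(10),4-dien-12,6-olide | C1C(=O)O[C@@H]2/C=C(\C)C[C@@H](O[Si](C)(C)C(C)(C)C)/C=C(/C)C[C@@H](OC(=O)[C@@](C)(O[Si](CC)(CC)CC)[C@H](C)O[Si](CC)(CC)CC)[C@@H]12 | intermediate
32 | 11-(dimethylaminomethyl) derivative of 31 (C11 epimers) | CN(C)CC1C(=O)O[C@@H]2/C=C(\C)C[C@@H](O[Si](C)(C)C(C)(C)C)/C=C(/C)C[C@@H](OC(=O)[C@@](C)(O[Si](CC)(CC)CC)[C@H](C)O[Si](CC)(CC)CC)[C@@H]12 | intermediate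
33 | trimethylammonium iodide from 32 | C[N+](C)(C)CC1C(=O)O[C@@H]2/C=C(\C)C[C@@H](O[Si](C)(C)C(C)(C)C)/C=C(/C)C[C@@H](OC(=O)[C@@](C)(O[Si](CC)(CC)CC)[C@H](C)O[Si](CC)(CC)CC)[C@@H]12.[I-] | intermediate
34 | tris-silyl ether of the target | C=C1C(=O)O[C@@H]2/C=C(\C)C[C@@H](O[Si](C)(C)C(C)(C)C)/C=C(/C)C[C@@H](OC(=O)[C@@](C)(O[Si](CC)(CC)CC)[C@H](C)O[Si](CC)(CC)CC)[C@@H]12 | intermediate
35 | CNP0402993.2 | C=C1C(=O)O[C@@H]2/C=C(\C)C[C@@H](O)/C=C(/C)C[C@@H](OC(=O)[C@@](C)(O)[C@H](C)O)[C@@H]12 | target

## Step count and risks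
Total steps: 20. Longest linear sequence: 15 steps (1, 2, 3, 4, 6, 7, 8, 9, 10, 15, 16, 17, 18, 19, 20, from (R)-epichlorohydrin).

Steps most likely to fail:

1. Step 18 (ring contraction). The chlorination may go to the lactone enolate instead of C1, the C1 carbanion may expel the β-silyloxy group, and the strong base may epimerise the episulfone and erode the Z-selectivity. Fallback: setting out from sulfide 27, the halogen is introduced at the sulfide oxidation level without any carbanion. N-Chlorosuccinimide in CCl4 at 0 °C should give, through the chlorosulfonium ion and thionium ion, the α-chloro sulfide F1 (a C10-chloro regioisomer would be equally competent). Oxidation with (n-Pr4N)RuO4 and N-methylmorpholine N-oxide over molecular sieves then gives the chloro sulfone 29, this time isolated. Compound 29 is contracted with a single equivalent of KOtBu in THF at −78 °C, so that the stepwise halo-sulfone form of the Ramberg–Bäcklund reaction comes back to the route at 31.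

2. Step 16 (macrocyclisation). Intermolecular S-alkylation may outrun ring closure, and the thiolate may re-add to the acrylate it has released. Fallback: setting out from enone 15, one sulfur atom stitches the ring. Slow addition of Na2S·9H2O (1 equiv) in EtOH/THF under high dilution should add hydrosulfide reversibly to the enone and alkylate the thiolate irreversibly at the C1 chloride, giving the macrocyclic keto sulfide F2. Reduction with LiBH(s-Bu)3 at −78 °C gives the macrocyclic alcohol F3, and Yamaguchi esterification of F3 with acid 23 returns to the route at 27.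

3. Step 10 (ketone reduction). Substrate control may give poor facial selectivity at C8, and the lithium alkoxide may take over the lactone acyl group (translactonisation to the 8,12-olide). Fallback: stereocontrol is moved from the substrate to the reagent. Setting out from ketone 16, reduction with catecholborane and (S)-2-methyl-CBS-oxazaborolidine in toluene at −78 °C (branched C7 as the large group, C9 methylene as the small one, a neutral boron alkoxide as product) should give the 8R alcohol and comes back at 17 with no new compound.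

## Further compounds
F1 | step 18 | 1-chloro derivative of sulfide 27 (α-chloro sulfide, C1 and C10 epimers) | C1C(=O)O[C@@H]2/C=C(\C)C[C@@H](O[Si](C)(C)C(C)(C)C)C(Cl)SC(C)C[C@@H](OC(=O)[C@@](C)(O[Si](CC)(CC)CC)[C@H](C)O[Si](CC)(CC)CC)[C@@H]12
F2 | step 16 | macrocyclic keto sulfide (eleven-membered thiacycle with C8 ketone, 2-silyl ether, C10 epimers) | C1C(=O)O[C@@H]2/C=C(\C)C[C@@H](O[Si](C)(C)C(C)(C)C)CSC(C)CC(=O)[C@@H]12
F3 | step 16 | macrocyclic 8R alcohol from F2 | C1C(=O)O[C@@H]2/C=C(\C)C[C@@H](O[Si](C)(C)C(C)(C)C)CSC(C)C[C@@H](O)[C@@H]12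
F0 | step 10 | none | none
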